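## Retrosynthetic overview

1. Camelliol C ⇐ final-step Ti(III) radical 6-endo cyclisation of an (S)-2,3-oxidosqualene carrying a phenylsulfonyl group on the allylic carbon next to the first C(Me)=CH; the tertiary radical formed on ring closure ejects PhSO2•, which fixes the ring alkene and removes the sulfone. This is the only ring and it is formed last.
2. That epoxy sulfone ⇐ α-alkylation of a C25 all-E allyl phenyl sulfone with (S)-(3,3-dimethyloxiranyl)methyl tosylate (Sharpless epoxidation of prenol).
3. C25 sulfone ⇐ C25 secondary 2-methylallylic alcohol (Pd allylic sulfonylation with 1,3-transposition) ⇐ mono Johnson–Claisen / DIBAL / isopropylidene Wittig on a symmetric C20 bis-allylic diol.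
4. C20 diol ⇐ two-directional isopropenyl-Grignard / Johnson–Claisen iteration from succinaldehyde, whose CH2CH2 becomes the tail-to-tail centre.

Assumption: succinaldehyde is taken as commercial and freshly distilled. Ring numbering used below: C1 (=CH), C2 (CH2), C3 (CHOH), C4 (CMe2), C5 (CH bearing the chain), C10 (C–Me).

## Route

**Step 1**
Reactants: 1 succinaldehyde (butanedial), 1 equiv; 2 isopropenylmagnesium bromide, 2 equiv incorporated (2.5 equiv used)
Product: 3 2,7-dimethylocta-1,7-diene-3,6-diol (dl/meso mixture)
Conditions: 2 (2.5 equiv), THF, –78 → 0 °C; aq NH4Cl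
Reagents that add atoms: isopropenylmagnesium bromide, C=C(C)[Mg]Br (the second equivalent of 2; one C3 unit per aldehyde)
Why: Double Grignard 1,2-addition, one isopropenyl unit per aldehyde (the intermediate lactolate re-opens under excess reagent); the two carbinol centres form unselectively, which is irrelevant because both are destroyed in step 2.

**Step 2**
Reactants: 3, 1 equiv; 4 trimethyl orthoacetate, 2 equiv incorporated (used in excess)
Product: 5 dimethyl (4E,8E)-4,9-dimethyldodeca-4,8-dienedioate
Conditions: MeC(OMe)3 (excess), EtCO2H (cat.), 110–140 °C, MeOH distilled off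
Reagents that add atoms: trimethyl orthoacetate, CC(OC)(OC)OC (the second equivalent of 4; each allylic alcohol takes up one CH2CO2Me unit and four MeOH are lost overall)
Why: Double Johnson orthoester Claisen rearrangement, one per allylic alcohol; the chair transition state with the chain equatorial (the Z-forming chair has a 1,3-diaxial clash with OMe) should give ≥97% E at each new trisubstituted alkene.

**Step 3**
Reactants: 5, 1 equiv; 2 isopropenylmagnesium bromide, 2 equiv incorporated (3 equiv used)
Product: 6 (6E,10E)-2,6,11,15-tetramethylhexadeca-1,6,10,15-tetraene-3,14-diol (diastereomer mixture)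
Conditions: DIBAL-H (2.1 equiv), CH2Cl2, –78 °C; then 2 (3 equiv), –78 → 0 °C; Rochelle salt
Reagents that add atoms: isopropenylmagnesium bromide, C=C(C)[Mg]Br (the second equivalent of 2; one C3 unit per ester terminus, both OMe groups are lost)
Why: One-pot half-reduction/Grignard addition at both ester termini; the aluminium hemiacetals collapse to the aldehydes on warming and are trapped in situ, so the enolisable dialdehyde is never isolated, and the unselective new carbinol centres are erased later.

**Step 4**
Reactants: 6, 1 equiv; 4 trimethyl orthoacetate, 1 equiv incorporated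
Product: 7 methyl (4E,8E,12E)-16-hydroxy-4,8,13,17-tetramethyloctadeca-4,8,12,17-tetraenoate (racemic)
Conditions: MeC(OMe)3 (3 equiv), EtCO2H (cat.), xylene, 135 °C, stopped at about 50% conversion; K2CO3/MeOH work-up; chromatography, 6 recycled
Reagents that add atoms: none
Why: The same Johnson–Claisen rearrangement (E ≥97%) run as a statistical mono-reaction to break the C2 symmetry; at best about 50% of 7 per pass, with the diol recovered and the over-reacted diester lost.

**Step 5**
Reactants: 7
Product: 8 (4E,8E,12E)-16-hydroxy-4,8,13,17-tetramethyloctadeca-4,8,12,17-tetraenal (racemic)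
Conditions: DIBAL-H (2.2 equiv), CH2Cl2, –78 °C; MeOH, Rochelle salt
Reagents that add atoms: none
Why: Low-temperature DIBAL partial reduction of the methyl ester (one equivalent is consumed by the free OH); the non-conjugated E-alkenes are untouched.

**Step 6**
Reactants: 8
Product: 9 (6E,10E,14E)-2,6,11,15,19-pentamethylicosa-1,6,10,14,18-pentaen-3-ol (racemic)
Conditions: i-PrPPh3I (2.5 equiv), n-BuLi, THF, 0 °C; then 8, –78 °C → rt
Reagents that add atoms: isopropyltriphenylphosphonium iodide, CC(C)[P+](c1ccccc1)(c1ccccc1)c1ccccc1.[I-] (transfers the C3 isopropylidene unit)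
Why: Wittig olefination with the non-stabilised isopropylidene ylide; the new alkene is Me2C=, so there is no E/Z issue, and the free hydroxyl is tolerated with excess ylide.

**Step 7**
Reactants: 9
Product: 10 (2E,6E,10E,14E)-2,6,11,15,19-pentamethylicosa-2,6,10,14,18-pentaen-1-yl phenyl sulfone
Conditions: PhSO2Na, Pd(OAc)2 (5 mol%), PPh3, Et3B, THF/DMF, 50 °C
Reagents that add atoms: sodium benzenesulfinate, [Na+].[O-]S(=O)c1ccccc1
Why: Tsuji–Trost allylic sulfonylation of the Et3B-activated alcohol with 1,3-transposition; sulfinate attacks the unhindered CH2 terminus of the π-allyl and, because sulfinate addition is reversible under Pd, the more stable primary E-trisubstituted allyl sulfone accumulates (expected about 9:1; minor Z isomer removed on AgNO3–silica).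

**Step 8**
Reactants: 11 prenol (3-methylbut-2-en-1-ol)
Product: 12 [(2S)-3,3-dimethyloxiran-2-yl]methyl 4-methylbenzenesulfonate
Conditions: Ti(OiPr)4 (5 mol%), L-(+)-DIPT (7 mol%), t-BuOOH, 4 Å MS, CH2Cl2, –20 °C; then P(OMe)3, Et3N, DMAP (cat.), TsCl, –10 °C
Reagents that add atoms: tert-butyl hydroperoxide, CC(C)(C)OO (epoxide O); tosyl chloride, Cc1ccc(cc1)S(Cl)(=O)=O
Why: Sharpless asymmetric epoxidation with in situ tosylation of the volatile glycidol; L-(+)-tartrate delivers oxygen with the same facial sense as geraniol → (2S,3S)-epoxygeraniol, giving the (2S) epoxide (about 90–95% ee).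

**Step 9**
Reactants: 10; 12
Product: 13 (2S)-3,3-dimethyl-2-[(3E,7E,11E,15E)-3,7,12,16,20-pentamethyl-2-(phenylsulfonyl)henicosa-3,7,11,15,19-pentaen-1-yl]oxirane, about 1:1 at the sulfone carbon
Conditions: n-BuLi (0.95 equiv), THF–DMPU, –78 °C; then 12 (1.1 equiv), –78 → –30 °C; cold aq NH4Cl quench
Reagents that add atoms: none
Why: Biellmann-type α-alkylation of the allyl sulfone carbanion by SN2 at the primary tosylate, with base kept slightly sub-stoichiometric so that product 13 is not deprotonated (its anion could close 3-exo onto the epoxide); the trisubstituted epoxide is a spectator, so its (S) centre is untouched, and the new sulfone stereocentre is erased in step 10.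

**Step 10**
Reactants: 13
Product: 14 camelliol C, (1S,5R)-4,6,6-trimethyl-5-[(3E,7E,11E)-3,8,12,16-tetramethylheptadeca-3,7,11,15-tetraen-1-yl]cyclohex-3-en-1-ol
Conditions: Cp2TiCl2 (2.5 equiv), Mn dust (8 equiv), THF, rt, slow addition of 13; aq NaH2PO4
Reagents that add atoms: none
Why: Proposed new method: Cp2TiCl opens the epoxide homolytically to the β-titanoxy tertiary radical at C4 (Nugent–RajanBabu), which closes 6-endo-trig onto the E allyl-sulfone alkene through a chair transition state with OTi and the chain both equatorial, so the (S)-epoxide carbon (C3) sets C5 as R with OH and side chain cis; the resulting tertiary C10 radical then ejects PhSO2• from C1 (intramolecular SH2′), which places the alkene only at C1=C10, stops the cascade at the monocycle and removes the sulfone from both epimers, while excess Ti(III) reduces PhSO2• to sulfinate to suppress 1,3-sulfonyl shifts and olefin isomerisation. The closest known reaction types are titanocene(III) epoxypolyene cyclisation (which, without the sulfone, would be expected to end in unselective β-H loss favouring the exocyclic alkene) and radical allylation or cyclisation onto allyl sulfones with loss of a sulfonyl radical.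

## Compound list

1 | succinaldehyde (butanedial) | O=CCCC=O | starting material
2 | isopropenylmagnesium bromide | C=C(C)[Mg]Br | starting material
3 | 2,7-dimethylocta-1,7-diene-3,6-diol (dl/meso) | C=C(C)C(O)CCC(O)C(C)=C | intermediate
4 | trimethyl orthoacetate | CC(OC)(OC)OC | starting material
5 | dimethyl (4E,8E)-4,9-dimethyldodeca-4,8-dienedioate | COC(=O)CC/C(C)=C/CC/C=C(\C)CCC(=O)OC | intermediate
6 | (6E,10E)-2,6,11,15-tetramethylhexadeca-1,6,10,15-tetraene-3,14-diol | C=C(C)C(O)CC/C(C)=C/CC/C=C(\C)CCC(O)C(C)=C | intermediate
7 | methyl (4E,8E,12E)-16-hydroxy-4,8,13,17-tetramethyloctadeca-4,8,12,17-tetraenoate | COC(=O)CC/C(C)=C/CC/C(C)=C/CC/C=C(\C)CCC(O)C(C)=C | intermediate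
8 | (4E,8E,12E)-16-hydroxy-4,8,13,17-tetramethyloctadeca-4,8,12,17-tetraenal | O=CCC/C(C)=C/CC/C(C)=C/CC/C=C(\C)CCC(O)C(C)=C | intermediate
9 | (6E,10E,14E)-2,6,11,15,19-pentamethylicosa-1,6,10,14,18-pentaen-3-ol | C=C(C)C(O)CC/C(C)=C/CC/C=C(\C)CC/C=C(\C)CCC=C(C)C | intermediate
10 | (2E,6E,10E,14E)-2,6,11,15,19-pentamethylicosa-2,6,10,14,18-pentaen-1-yl phenyl sulfone | O=S(=O)(C/C(C)=C/CC/C(C)=C/CC/C=C(\C)CC/C=C(\C)CCC=C(C)C)c1ccccc1 | intermediate
11 | prenol (3-methylbut-2-en-1-ol) | CC(C)=CCO | starting material
12 | [(2S)-3,3-dimethyloxiran-2-yl]methyl 4-methylbenzenesulfonate | CC1(C)O[C@H]1COS(=O)(=O)c1ccc(C)cc1 | intermediate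
13 | (2S)-3,3-dimethyl-2-[(3E,7E,11E,15E)-3,7,12,16,20-pentamethyl-2-(phenylsulfonyl)henicosa-3,7,11,15,19-pentaen-1-yl]oxirane (epimers at the sulfone carbon) | CC1(C)O[C@H]1CC(S(=O)(=O)c1ccccc1)/C(C)=C/CC/C(C)=C/CC/C=C(\C)CC/C=C(\C)CCC=C(C)C | intermediate
14 | camelliol C | CC(C)=CCC/C(C)=C/CC/C(C)=C/CC/C=C(\C)CC[C@@H]1C(C)=CC[C@H](O)C1(C)C | target

## Step count and risks

Total steps: 10. Longest linear sequence: 9 (steps 1–7, 9, 10; step 8 is a one-step side branch).

Steps most likely to fail:

1. **Step 10 (radical cyclisation with sulfonyl-radical loss).** Risks are epoxide deoxygenation or reduction before ring closure, and radical-chain 1,3-sulfonyl shift of 13. Fallback: form the ring first on a C15 epoxy allyl sulfone that carries a protected terminal allylic alcohol, where the radical step is easier to optimise. Then join the farnesyl half by Biellmann alkylation of farnesyl phenyl sulfone with the derived allylic bromide and remove that sulfone with Pd(dppp)Cl2/LiBHEt3.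
2. **Step 7 (Pd allylic sulfonylation).** Risk is a poor E/Z ratio, because the 2-methyl group on the π-allyl weakens the usual syn preference, plus some branched sulfone. Fallback: replace the Pd step with a [2,3]-sigmatropic transposition. Treat 9 with PhSCl/Et3N so the allyl sulfenate rearranges to the primary E-allyl phenyl sulfoxide, then oxidise sulfur to the sulfone 10 with (NH4)6Mo7O24/H2O2 (one more step).
3. **Step 9 (alkylation with the epoxy tosylate).** Risks are sluggish SN2 of the branched allyl sulfone anion and, if 13 is deprotonated, 3-exo closure onto the epoxide to a cyclopropyl carbinol. Fallback: carry the oxygenation as a protected diol. Alkylate 10 with the acetonide-protected 2,3-dihydroxy-3-methylbutyl iodide (from asymmetric dihydroxylation of a prenyl derivative, diol enantiomer chosen to allow for inversion), then deprotect, mesylate the secondary hydroxyl and close with K2CO3/MeOH to give the (S)-epoxide 13.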